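**Plan**

- Numbering: C1 = OCH2, C2 = CH, C3 = ArCH(OH), C4–C6 = CH2–CH=CH–Ar. The retrosynthesis cuts the C1–O ester bond, then the C3–aryl and C3–O bonds, then the C2–C4 bond back to diethyl malonate and a 3,4-dimethoxycinnamyl carbonate.
- Enabling feature: C3 is a secondary benzylic carbinol carbon bonded to C2, a hydroxyl oxygen and a 3,4-dimethoxyphenyl ring. As the OCH2 carbon of a carbamate it can be lithiated, take that benzene ring from boron and keep boron as the future OH. The target is an open chain carrying two benzene rings, so no ring is closed.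
- Forward: cinnamylation of malonate, reduction to the prochiral 1,3-diol, lipase desymmetrisation, TBS on the C1 arm and carbamate on the C3 arm, lithiation–borylation–oxidation, desilylation, Mitsunobu esterification at C1 with a silyl-protected Z acid (four steps from crotonaldehyde), final desilylation.
- Stereochemistry: C2 comes from the enzymatic desymmetrisation. C3 comes from (+)-sparteine-controlled deprotonation, relayed by stereospecific borylation, 1,2-shift and oxidation. The E C5=C6 bond comes from the cinnamyl alcohol, and the Z acrylate from an α-bromoenal whose geometry is kept through bromine–lithium exchange and carboxylation.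

Key step: step 8

Assumption: the Burkholderia cepacia lipase is taken to acetylate the pro-R hydroxymethyl arm of the 2-(arylallyl)propane-1,3-diol, as its size-based preference for primary alcohols and its behaviour towards 2-benzylpropane-1,3-diols suggest; the order silylation, deacetylation, carbamoylation is chosen to match.

**Route**

Step 1
Reactants: 1 (E)-3-(3,4-dimethoxyphenyl)prop-2-en-1-ol
Product: 2 ethyl (E)-3-(3,4-dimethoxyphenyl)allyl carbonate
Conditions: ClCO2Et, pyridine, CH2Cl2, 0 °C
Reagents that add atoms: ethyl chloroformate, CCOC(=O)Cl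
Why: O-acylation of the primary allylic alcohol with a chloroformate (carbonate formation) supplies the leaving group for palladium allylation without touching the E styrene.

Step 2
Reactants: 2 ethyl (E)-3-(3,4-dimethoxyphenyl)allyl carbonate; 3 diethyl malonate
Product: 4 diethyl 2-[(E)-3-(3,4-dimethoxyphenyl)allyl]malonate
Conditions: Pd(PPh3)4 (3 mol%), 3 (3 equiv), THF, 50 °C
Reagents that add atoms: none
Why: Tsuji–Trost allylation under base-free carbonate conditions, in which zerovalent palladium ionises the carbonate, the ethoxide released with CO2 deprotonates the malonate, and attack at the unsubstituted terminus of the aryl-conjugated π-allyl should give the linear E product, excess malonate suppressing double allylation.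

Step 3
Reactants: 4 diethyl 2-[(E)-3-(3,4-dimethoxyphenyl)allyl]malonate
Product: 5 2-[(E)-3-(3,4-dimethoxyphenyl)allyl]propane-1,3-diol
Conditions: LiAlH4, THF, 0 °C to rt; Fieser work-up
Reagents that add atoms: none
Why: Hydride reduction of both esters gives the prochiral 1,3-diol, and the isolated styrene is not reduced by LiAlH4.

Step 4
Reactants: 5 2-[(E)-3-(3,4-dimethoxyphenyl)allyl]propane-1,3-diol
Product: 6 (R)-2-[(E)-3-(3,4-dimethoxyphenyl)allyl]-3-hydroxypropyl acetate
Conditions: Burkholderia cepacia lipase (Amano PS, immobilised), vinyl acetate, tBuOMe, 25 °C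
Reagents that add atoms: vinyl acetate, CC(=O)OC=C
Why: Lipase-catalysed enantiotopic-group-selective transesterification (desymmetrisation of a prochiral 2-substituted propane-1,3-diol) with an irreversible acyl donor: the enzyme is expected to acylate the pro-R hydroxymethyl arm when the 2-substituent is a large arylalkyl group, which sets C2, and letting a little diacetate form consumes the minor enantiomer.

Step 5
Reactants: 6 (R)-2-[(E)-3-(3,4-dimethoxyphenyl)allyl]-3-hydroxypropyl acetate
Product: 7 (S)-3-[(tert-butyldimethylsilyl)oxy]-2-[(E)-3-(3,4-dimethoxyphenyl)allyl]propyl acetate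
Conditions: TBSCl, imidazole, CH2Cl2, 0 °C
Reagents that add atoms: tert-butyldimethylsilyl chloride, CC(C)(C)[Si](C)(C)Cl
Why: Silyl ether formation at the free primary hydroxyl under imidazole is fast and nearly neutral, so the acetate should not shift between the two arms (which would scramble C2); the descriptor becomes S only because the silyloxymethyl arm now outranks the acetoxymethyl arm.

Step 6
Reactants: 7 (S)-3-[(tert-butyldimethylsilyl)oxy]-2-[(E)-3-(3,4-dimethoxyphenyl)allyl]propyl acetate
Product: 8 (S)-3-[(tert-butyldimethylsilyl)oxy]-2-[(E)-3-(3,4-dimethoxyphenyl)allyl]propan-1-ol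
Conditions: K2CO3 (0.2 equiv), MeOH, 0 °C
Reagents that add atoms: none
Why: Base-catalysed transesterification (methanolysis) of the acetate with catalytic K2CO3 at 0 °C should leave the primary TBS ether in place and generate too little alkoxide for a silyl shift across the 1,3-diol, so C2 is preserved.

Step 7
Reactants: 8 (S)-3-[(tert-butyldimethylsilyl)oxy]-2-[(E)-3-(3,4-dimethoxyphenyl)allyl]propan-1-ol
Product: 9 (S)-3-[(tert-butyldimethylsilyl)oxy]-2-[(E)-3-(3,4-dimethoxyphenyl)allyl]propyl N,N-diisopropylcarbamate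
Conditions: iPr2NCOCl, Et3N, CH2Cl2, reflux
Reagents that add atoms: N,N-diisopropylcarbamoyl chloride, CC(C)N(C(C)C)C(=O)Cl
Why: Carbamoylation of the primary alcohol with a carbamoyl chloride under amine base, chosen over NaH so that no free alkoxide can trigger a 1,5-silyl shift, installs the group that directs lithiation and later departs from C3.

Step 8
Reactants: 9 (S)-3-[(tert-butyldimethylsilyl)oxy]-2-[(E)-3-(3,4-dimethoxyphenyl)allyl]propyl N,N-diisopropylcarbamate; 10 2-(3,4-dimethoxyphenyl)-4,4,5,5-tetramethyl-1,3,2-dioxaborolane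
Product: 14 (1S,2R)-3-[(tert-butyldimethylsilyl)oxy]-1-(3,4-dimethoxyphenyl)-2-[(E)-3-(3,4-dimethoxyphenyl)allyl]propan-1-ol, via lithiated carbamate 11 (not isolated), via lithium boronate complex 12 (not isolated), via secondary pinacol boronic ester 13 (not isolated)
Conditions: sBuLi (1.2 equiv), (+)-sparteine (1.2 equiv), Et2O, −78 °C, 5 h; 10 (1.3 equiv), −78 °C, 1 h; MgBr2·OEt2, −78 °C to reflux; then 30% H2O2, 2 M NaOH, THF, 0 °C to rt
Reagents that add atoms: hydrogen peroxide, OO
Why: Mechanism: the carbamate carbonyl pre-complexes sBuLi·(+)-sparteine, which removes the pro-R hydrogen of the C3 methylene to give the configurationally stable α-lithio carbamate 11, 10 traps it with retention as boronate complex 12, the 3,4-dimethoxyphenyl ring shifts from boron to C3 anti to the departing carbamate (inversion, MgBr2 assisting the leaving group) to give 13, and alkaline H2O2 turns C–B into C–O with retention. The closest known reaction type is the sparteine-mediated lithiation–borylation of primary O-alkyl carbamates with aryl pinacol boronic esters (a Matteson-type 1,2-metallate rearrangement) followed by oxidation to secondary benzylic alcohols. No ring is closed; the step makes the C3–aryl and C3–O bonds of an open chain. The new C3 stereocentre (S) is under reagent control, since (+)-sparteine selects the C3 hydrogen other than the pro-S one taken by its antipode and the retention–inversion–retention sequence relays that choice, whereas the neighbouring C2 centre can only make the deprotonation matched or mismatched. The step needs chemoselectivity for carbamate-directed deprotonation over addition of sBuLi to the C5=C6 styrene, allylic deprotonation at C4 and ortho-lithiation of the dimethoxybenzene rings, and this should be secured by the complex-induced proximity effect of the carbamate at −78 °C in Et2O with only a slight excess of base. Cyclisation of 11 onto the styrene would require a four-membered exo or five-membered endo closure and is not expected, the electron-rich aryl group should migrate readily, and the C1 silyl ether is inert.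

Step 9
Reactants: 14 (1S,2R)-3-[(tert-butyldimethylsilyl)oxy]-1-(3,4-dimethoxyphenyl)-2-[(E)-3-(3,4-dimethoxyphenyl)allyl]propan-1-ol
Product: 15 (1S,2R)-1-(3,4-dimethoxyphenyl)-2-[(E)-3-(3,4-dimethoxyphenyl)allyl]propane-1,3-diol
Conditions: Bu4NF, THF, 0 °C to rt
Reagents that add atoms: none
Why: Fluoride-mediated cleavage of the primary TBS ether (desilylation) meets no other silyl group, ester or base-sensitive function and touches neither stereocentre.

Step 10
Reactants: 16 (E)-but-2-enal (crotonaldehyde)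
Product: 18 (Z)-2-bromobut-2-enal, via 2,3-dibromobutanal 17 (not isolated)
Conditions: Br2, CH2Cl2, 0 °C; then Et3N, 0 °C to rt
Reagents that add atoms: bromine, BrBr
Why: Bromine addition to the enal followed by amine-induced dehydrobromination (E1cB through the α-bromo enolate) should give the α-bromoenal as the more stable isomer with CHO trans to the methyl group, that is Br cis to CH3 (Z).

Step 11
Reactants: 18 (Z)-2-bromobut-2-enal
Product: 19 (Z)-2-bromobut-2-en-1-ol
Conditions: NaBH4, CeCl3·7H2O, MeOH, 0 °C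
Reagents that add atoms: none
Why: Luche 1,2-reduction of the enal gives the allylic alcohol with the alkene geometry unchanged.

Step 12
Reactants: 19 (Z)-2-bromobut-2-en-1-ol
Product: 20 (Z)-[(2-bromobut-2-en-1-yl)oxy](tert-butyl)dimethylsilane
Conditions: TBSCl, imidazole, CH2Cl2, 0 °C to rt
Reagents that add atoms: tert-butyldimethylsilyl chloride, CC(C)(C)[Si](C)(C)Cl
Why: Standard silyl ether formation protects the hydroxyl that must not compete in the later esterification and is removable at the end with buffered HF.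

Step 13
Reactants: 20 (Z)-[(2-bromobut-2-en-1-yl)oxy](tert-butyl)dimethylsilane
Product: 22 (Z)-2-{[(tert-butyldimethylsilyl)oxy]methyl}but-2-enoic acid, via vinyllithium 21 (not isolated)
Conditions: tBuLi (2.1 equiv), Et2O, −78 °C, 15 min; CO2, −78 °C to 0 °C; cold 0.5 M HCl to pH 3
Reagents that add atoms: carbon dioxide, O=C=O
Why: Bromine–lithium exchange on a vinyl bromide and carboxylation of the vinyllithium both proceed with retention, so CO2H ends up cis to CH3 (Z acid), and the immediate CO2 quench at −78 °C should forestall silyl migration to carbon or loss of silanolate.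

Step 14
Reactants: 15 (1S,2R)-1-(3,4-dimethoxyphenyl)-2-[(E)-3-(3,4-dimethoxyphenyl)allyl]propane-1,3-diol; 22 (Z)-2-{[(tert-butyldimethylsilyl)oxy]methyl}but-2-enoic acid
Product: 23 (2R,3S)-3-(3,4-dimethoxyphenyl)-2-[(E)-3-(3,4-dimethoxyphenyl)allyl]-3-hydroxypropyl (Z)-2-{[(tert-butyldimethylsilyl)oxy]methyl}but-2-enoate
Conditions: PPh3 (1.05 equiv), diisopropyl azodicarboxylate (1.05 equiv, added last), 22 (1.1 equiv), THF, 0 °C
Reagents that add atoms: none
Why: Mitsunobu esterification activates the unhindered primary C1 hydroxyl as its oxyphosphonium and lets the carboxylate displace it, so the acid never becomes an acylating agent (no Z to E drift of the angelate-type double bond) and the hindered secondary benzylic C3 hydroxyl is expected to stay free.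

Step 15
Reactants: 23 (2R,3S)-3-(3,4-dimethoxyphenyl)-2-[(E)-3-(3,4-dimethoxyphenyl)allyl]-3-hydroxypropyl (Z)-2-{[(tert-butyldimethylsilyl)oxy]methyl}but-2-enoate
Product: 24 (2R,3S)-3-(3,4-dimethoxyphenyl)-2-[(E)-3-(3,4-dimethoxyphenyl)allyl]-3-hydroxypropyl (Z)-2-(hydroxymethyl)but-2-enoate
Conditions: HF·pyridine, pyridine, THF, 0 °C to rt
Reagents that add atoms: none
Why: Buffered HF desilylation of the primary allylic TBS ether avoids the basic conditions that could cause a 1,3-acyl shift to the C3 hydroxyl or isomerise the Z alkene.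

**Compound list**

1 | (E)-3-(3,4-dimethoxyphenyl)prop-2-en-1-ol | OC/C=C/c1ccc(OC)c(OC)c1 | starting material
2 | ethyl (E)-3-(3,4-dimethoxyphenyl)allyl carbonate | CCOC(=O)OC/C=C/c1ccc(OC)c(OC)c1 | intermediate
3 | diethyl malonate | CCOC(=O)CC(=O)OCC | starting material
4 | diethyl 2-[(E)-3-(3,4-dimethoxyphenyl)allyl]malonate | CCOC(=O)C(C/C=C/c1ccc(OC)c(OC)c1)C(=O)OCC | intermediate
5 | 2-[(E)-3-(3,4-dimethoxyphenyl)allyl]propane-1,3-diol | OCC(CO)C/C=C/c1ccc(OC)c(OC)c1 | intermediate
6 | (R)-2-[(E)-3-(3,4-dimethoxyphenyl)allyl]-3-hydroxypropyl acetate | CC(=O)OC[C@H](C/C=C/c1ccc(OC)c(OC)c1)CO | intermediate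
7 | (S)-3-[(tert-butyldimethylsilyl)oxy]-2-[(E)-3-(3,4-dimethoxyphenyl)allyl]propyl acetate | CC(=O)OC[C@H](C/C=C/c1ccc(OC)c(OC)c1)CO[Si](C)(C)C(C)(C)C | intermediate
8 | (S)-3-[(tert-butyldimethylsilyl)oxy]-2-[(E)-3-(3,4-dimethoxyphenyl)allyl]propan-1-ol | OC[C@H](C/C=C/c1ccc(OC)c(OC)c1)CO[Si](C)(C)C(C)(C)C | intermediate
9 | (S)-3-[(tert-butyldimethylsilyl)oxy]-2-[(E)-3-(3,4-dimethoxyphenyl)allyl]propyl N,N-diisopropylcarbamate | CC(C)N(C(C)C)C(=O)OC[C@H](C/C=C/c1ccc(OC)c(OC)c1)CO[Si](C)(C)C(C)(C)C | intermediate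
10 | 2-(3,4-dimethoxyphenyl)-4,4,5,5-tetramethyl-1,3,2-dioxaborolane | COc1ccc(B2OC(C)(C)C(C)(C)O2)cc1OC | starting material
11 | (1R,2R)-3-[(tert-butyldimethylsilyl)oxy]-2-[(E)-3-(3,4-dimethoxyphenyl)allyl]-1-lithiopropyl N,N-diisopropylcarbamate (sparteine-ligated; Li in place of the pro-R hydrogen) | CC(C)N(C(C)C)C(=O)O[C@H]([Li])[C@H](C/C=C/c1ccc(OC)c(OC)c1)CO[Si](C)(C)C(C)(C)C | intermediate
12 | lithium (1R,2R)-boronate complex: the carbon that carried Li now carries the B(aryl)(pinacolato) unit, with the carbamate still attached | CC(C)N(C(C)C)C(=O)O[C@H]([B-]1(c2ccc(OC)c(OC)c2)OC(C)(C)C(C)(C)O1)[C@H](C/C=C/c1ccc(OC)c(OC)c1)CO[Si](C)(C)C(C)(C)C.[Li+] | intermediate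
13 | 2-[(1S,2S)-3-[(tert-butyldimethylsilyl)oxy]-1-(3,4-dimethoxyphenyl)-2-[(E)-3-(3,4-dimethoxyphenyl)allyl]propyl]-4,4,5,5-tetramethyl-1,3,2-dioxaborolane | CC(C)(C)[Si](C)(C)OC[C@@H](C/C=C/c1ccc(OC)c(OC)c1)[C@H](B1OC(C)(C)C(C)(C)O1)c1ccc(OC)c(OC)c1 | intermediate
14 | (1S,2R)-3-[(tert-butyldimethylsilyl)oxy]-1-(3,4-dimethoxyphenyl)-2-[(E)-3-(3,4-dimethoxyphenyl)allyl]propan-1-ol | CC(C)(C)[Si](C)(C)OC[C@@H](C/C=C/c1ccc(OC)c(OC)c1)[C@H](O)c1ccc(OC)c(OC)c1 | intermediate
15 | (1S,2R)-1-(3,4-dimethoxyphenyl)-2-[(E)-3-(3,4-dimethoxyphenyl)allyl]propane-1,3-diol | OC[C@@H](C/C=C/c1ccc(OC)c(OC)c1)[C@H](O)c1ccc(OC)c(OC)c1 | intermediate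
16 | (E)-but-2-enal | C/C=C/C=O | starting material
17 | (2R*,3S*)-2,3-dibromobutanal (racemic, from anti addition) | C[C@H](Br)[C@H](Br)C=O | intermediate
18 | (Z)-2-bromobut-2-enal | C/C=C(\Br)C=O | intermediate
19 | (Z)-2-bromobut-2-en-1-ol | C/C=C(\Br)CO | intermediate
20 | (Z)-[(2-bromobut-2-en-1-yl)oxy](tert-butyl)dimethylsilane | C/C=C(\Br)CO[Si](C)(C)C(C)(C)C | intermediate
21 | vinyllithium from 20 (Li in place of Br, geometry retained) | C/C=C(\[Li])CO[Si](C)(C)C(C)(C)C | intermediate
22 | (Z)-2-{[(tert-butyldimethylsilyl)oxy]methyl}but-2-enoic acid | C/C=C(/CO[Si](C)(C)C(C)(C)C)C(=O)O | intermediate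
23 | (2R,3S)-3-(3,4-dimethoxyphenyl)-2-[(E)-3-(3,4-dimethoxyphenyl)allyl]-3-hydroxypropyl (Z)-2-{[(tert-butyldimethylsilyl)oxy]methyl}but-2-enoate | C/C=C(/CO[Si](C)(C)C(C)(C)C)C(=O)OC[C@@H](C/C=C/c1ccc(OC)c(OC)c1)[C@H](O)c1ccc(OC)c(OC)c1 | intermediate
24 | (2R,3S)-3-(3,4-dimethoxyphenyl)-2-[(E)-3-(3,4-dimethoxyphenyl)allyl]-3-hydroxypropyl (Z)-2-(hydroxymethyl)but-2-enoate | C/C=C(/CO)C(=O)OC[C@@H](C/C=C/c1ccc(OC)c(OC)c1)[C@H](O)c1ccc(OC)c(OC)c1 | target

**Summary**

Total step count: 15. Longest linear sequence: 11 steps (steps 1–9, 14, 15); the acid 22 is made in a 4-step side branch (steps 10–13).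

Steps most likely to fail, with fallbacks:

Step 8. Deprotonation may be slow or unselective. The diamine may be mismatched with the C2 centre, sBuLi may add to the C5=C6 styrene, or a ring or the C4 position may be lithiated. In that case the C3–aryl bond would be made by carbonyl addition, setting out from alcohol 8. Dess–Martin periodinane/NaHCO3 oxidation would give the aldehyde (R)-3-[(tert-butyldimethylsilyl)oxy]-2-[(E)-3-(3,4-dimethoxyphenyl)allyl]propanal F1. Addition of 3,4-dimethoxyphenylmagnesium bromide (THF, −78 °C) would give 14 together with its C1 epimer (1R,2R)-3-[(tert-butyldimethylsilyl)oxy]-1-(3,4-dimethoxyphenyl)-2-[(E)-3-(3,4-dimethoxyphenyl)allyl]propan-1-ol F2. Dess–Martin oxidation of the mixture would give the ketone (R)-3-[(tert-butyldimethylsilyl)oxy]-1-(3,4-dimethoxyphenyl)-2-[(E)-3-(3,4-dimethoxyphenyl)allyl]propan-1-one F3. Corey–Bakshi–Shibata reduction with 1-methyl-3,3-diphenyltetrahydro-1H,3H-pyrrolo[1,2-c][1,3,2]oxazaborole (the enantiomer that delivers the S carbinol) and BH3·SMe2 rejoins the route at 14.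

Step 4. The lipase may discriminate poorly between the two hydroxymethyl arms or acetylate the opposite one. C2 would then be set by an oxazolidinone auxiliary, setting out from malonate 4. Saponification and thermal decarboxylation (NaOH, aq. EtOH; H3O+; 150 °C) would give (E)-5-(3,4-dimethoxyphenyl)pent-4-enoic acid F4. Acylation of lithiated (S)-4-benzyloxazolidin-2-one through the pivaloyl mixed anhydride would give (S)-4-benzyl-3-[(E)-5-(3,4-dimethoxyphenyl)pent-4-enoyl]oxazolidin-2-one F5. Hydroxymethylation of its TiCl4/iPr2NEt enolate with 1,3,5-trioxane, on the face away from the benzyl group, would give (S)-4-benzyl-3-[(2R,4E)-5-(3,4-dimethoxyphenyl)-2-(hydroxymethyl)pent-4-enoyl]oxazolidin-2-one F6. Silylation (TBSCl, imidazole) would give (S)-4-benzyl-3-[(2R,4E)-2-{[(tert-butyldimethylsilyl)oxy]methyl}-5-(3,4-dimethoxyphenyl)pent-4-enoyl]oxazolidin-2-one F7. LiBH4 reduction releases the auxiliary and comes back to the route at alcohol 8.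

Step 14. The Mitsunobu betaine may also activate the secondary, electron-rich benzylic C3 hydroxyl, leading to esterification with inversion, oxetane closure or elimination. That hydroxyl would then be masked first, setting out from 14. TBSOTf/2,6-lutidine would give (1S,2R)-1,3-bis[(tert-butyldimethylsilyl)oxy]-1-(3,4-dimethoxyphenyl)-2-[(E)-3-(3,4-dimethoxyphenyl)allyl]propane F8. Selective cleavage of the primary silyl ether (HF·pyridine, pyridine, THF, 0 °C) would give (2R,3S)-3-[(tert-butyldimethylsilyl)oxy]-3-(3,4-dimethoxyphenyl)-2-[(E)-3-(3,4-dimethoxyphenyl)allyl]propan-1-ol F9. Mitsunobu esterification with acid 22 would give (2R,3S)-3-[(tert-butyldimethylsilyl)oxy]-3-(3,4-dimethoxyphenyl)-2-[(E)-3-(3,4-dimethoxyphenyl)allyl]propyl (Z)-2-{[(tert-butyldimethylsilyl)oxy]methyl}but-2-enoate F10. Removal of both silyl groups with HF·pyridine comes back to the route at the target 24.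

Further compounds
F1 | step 8 | (R)-3-[(tert-butyldimethylsilyl)oxy]-2-[(E)-3-(3,4-dimethoxyphenyl)allyl]propanal | CC(C)(C)[Si](C)(C)OC[C@@H](C/C=C/c1ccc(OC)c(OC)c1)C=O
F2 | step 8 | (1R,2R)-3-[(tert-butyldimethylsilyl)oxy]-1-(3,4-dimethoxyphenyl)-2-[(E)-3-(3,4-dimethoxyphenyl)allyl]propan-1-ol | CC(C)(C)[Si](C)(C)OC[C@@H](C/C=C/c1ccc(OC)c(OC)c1)[C@@H](O)c1ccc(OC)c(OC)c1
F3 | step 8 | (R)-3-[(tert-butyldimethylsilyl)oxy]-1-(3,4-dimethoxyphenyl)-2-[(E)-3-(3,4-dimethoxyphenyl)allyl]propan-1-one | CC(C)(C)[Si](C)(C)OC[C@@H](C/C=C/c1ccc(OC)c(OC)c1)C(=O)c1ccc(OC)c(OC)c1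
F4 | step 4 | (E)-5-(3,4-dimethoxyphenyl)pent-4-enoic acid | OC(=O)CC/C=C/c1ccc(OC)c(OC)c1
F5 | step 4 | (S)-4-benzyl-3-[(E)-5-(3,4-dimethoxyphenyl)pent-4-enoyl]oxazolidin-2-one | O=C1OC[C@H](Cc2ccccc2)N1C(=O)CC/C=C/c1ccc(OC)c(OC)c1
F6 | step 4 | (S)-4-benzyl-3-[(2R,4E)-5-(3,4-dimethoxyphenyl)-2-(hydroxymethyl)pent-4-enoyl]oxazolidin-2-one | O=C1OC[C@H](Cc2ccccc2)N1C(=O)[C@@H](CO)C/C=C/c1ccc(OC)c(OC)c1
F7 | step 4 | (S)-4-benzyl-3-[(2R,4E)-2-{[(tert-butyldimethylsilyl)oxy]methyl}-5-(3,4-dimethoxyphenyl)pent-4-enoyl]oxazolidin-2-one | O=C1OC[C@H](Cc2ccccc2)N1C(=O)[C@@H](CO[Si](C)(C)C(C)(C)C)C/C=C/c1ccc(OC)c(OC)c1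
F8 | step 14 | (1S,2R)-1,3-bis[(tert-butyldimethylsilyl)oxy]-1-(3,4-dimethoxyphenyl)-2-[(E)-3-(3,4-dimethoxyphenyl)allyl]propane | CC(C)(C)[Si](C)(C)OC[C@@H](C/C=C/c1ccc(OC)c(OC)c1)[C@H](O[Si](C)(C)C(C)(C)C)c1ccc(OC)c(OC)c1
F9 | step 14 | (2R,3S)-3-[(tert-butyldimethylsilyl)oxy]-3-(3,4-dimethoxyphenyl)-2-[(E)-3-(3,4-dimethoxyphenyl)allyl]propan-1-ol | OC[C@@H](C/C=C/c1ccc(OC)c(OC)c1)[C@H](O[Si](C)(C)C(C)(C)C)c1ccc(OC)c(OC)c1
F10 | step 14 | (2R,3S)-3-[(tert-butyldimethylsilyl)oxy]-3-(3,4-dimethoxyphenyl)-2-[(E)-3-(3,4-dimethoxyphenyl)allyl]propyl (Z)-2-{[(tert-butyldimethylsilyl)oxy]methyl}but-2-enoate | C/C=C(/CO[Si](C)(C)C(C)(C)C)C(=O)OC[C@@H](C/C=C/c1ccc(OC)c(OC)c1)[C@H](O[Si](C)(C)C(C)(C)C)c1ccc(OC)c(OC)c1
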